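## Retrosynthetic overview
1. The target's three acyl groups come last: the C1 isovalerate by one-pot desilylative acylation of an anomeric silyl ether, the C11 isovalerate by acylation after Luche reduction of a C4-formyl enol ether, and the C10 acetate from the Payne opening.
2. The 7β-OH / 8α-OH / 10-OAc cluster comes from a Payne rearrangement–acetolysis of the β-epoxide of the C7=C8–C10-OH allylic alcohol (key new step). The epoxide forms on the convex face, and the Payne inversion moves the C8 oxygen to the α face.
3. Both rings and the C1, C5 and C9 centres are carried intact from chiral-pool (−)-genipin, so no ring is built. The only new ring is the oxirane, which is formed and then transposed.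
4. The C4 ester is taken to the aldehyde level so it can stay electron-poor through the oxidations and be reduced selectively with NaBH4 at the end, next to the acetate.

Assumptions: commercial (−)-genipin (1R,4aS,7aS) is the starting material. Its lactol C1 epimerises, so C1 is left unspecified in the intermediates and is set in Step 10.

## Route

**Step 1**
Reactants: 1 (genipin); 2 (tert-butyldimethylsilyl chloride)
Product: 3 (10-O-TBS genipin, lactol)
Conditions: TBSCl, Et3N, cat. DMAP, CH2Cl2, 0 °C
Reagents that add atoms: TBSCl, CC(C)(C)[Si](C)(C)Cl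
Why: Chemoselective silylation of the unhindered primary allylic OH over the hindered lactol OH; no new stereocentre (C1 is an equilibrating lactol).

**Step 2**
Reactants: 3; 4 (TIPSOTf)
Product: 5 (1-O-TIPS, 10-O-TBS methyl ester, C1 epimeric mixture)
Conditions: TIPSOTf, 2,6-lutidine, CH2Cl2, −78 → 0 °C
Reagents that add atoms: TIPSOTf, CC(C)[Si](C(C)C)(C(C)C)OS(=O)(=O)C(F)(F)F
Why: Silylation of the lactol gives a base-stable, DIBAL-stable, acid-robust acetal protecting group. The C1 epimers are irrelevant because C1 is reset in Step 10.

**Step 3**
Reactants: 5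
Product: 6 (C11 allylic alcohol)
Conditions: DIBAL-H (3.5 equiv), CH2Cl2/toluene, −78 → −20 °C; Rochelle salt work-up
Reagents that add atoms: none (hydride only)
Why: DIBAL reduction of the vinylogous carbonate ester to the allylic alcohol. Both silyl ethers survive, and the alkene and stereocentres are untouched.

**Step 4**
Reactants: 6
Product: 7 (C4-formyl enol ether, the push–pull enal)
Conditions: activated MnO2 (15 equiv), CH2Cl2, rt
Reagents that add atoms: none
Why: MnO2 oxidises only the activated allylic alcohol, because C10 is silylated. The product is a stable β-alkoxyenal that keeps the enol ether electron-poor for the oxidations that follow.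

**Step 5**
Reactants: 7
Product: 8 (10-OH enal, 1-O-TIPS)
Conditions: PPTS (0.3 equiv), MeOH/CH2Cl2, 30 °C
Reagents that add atoms: none
Why: Mild acidic methanolysis removes the primary TBS ether selectively. The TIPS acetal survives because it is much more acid-stable and the acetal oxygen is deactivated by the enal.

**Step 6**
Reactants: 8; 9 (tert-butyl hydroperoxide)
Product: 10 (7β,8β-epoxy alcohol)
Conditions: VO(acac)2 (5 mol %), TBHP, CH2Cl2, 4 Å MS, 0 °C → rt
Reagents that add atoms: TBHP, CC(C)(C)OO (O-atom donor)
Why: Hydroxyl-directed (vanadium) epoxidation of the allylic alcohol occurs on the convex β face, the face of H5/H9, because the cis-fused pyran ring blocks the α face. This sets the C7 oxygen configuration, which is retained to the target. The push–pull enol ether is inert.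

**Step 7**
Reactants: 10; 11 (CsOAc); 12 (AcOH)
Product: 13 (7β-OH, 8α-OH, 10-OAc enal)
Conditions: Cs2CO3 (0.2 equiv), CsOAc (3 equiv), AcOH (3 equiv), DMF, 45 °C
Reagents that add atoms: CsOAc, CC(=O)[O-].[Cs+]; AcOH, CC(=O)O
Why: Proposed new method: a Payne rearrangement–carboxylate opening cascade on a cyclic, acetal-bearing epoxy alcohol. The closest known reaction type is Payne rearrangement/nucleophilic opening with thiolates, amines or hydroxide on acyclic epoxy alcohols. The C10 alkoxide attacks C8 anti to the epoxide C–O bond (3-exo-tet, inversion). This gives a spiro 8,10-oxirane with its oxygen on the α face, and releases the 7β-alkoxide, which is protonated by AcOH. The strained cyclopentene oxide thus converts to the spiro oxirane, and the buffered cesium acetate then opens it by SN2 at the unhindered C10 CH2. The C8–O bond is untouched, so C8 keeps the α oxygen and ends as the tertiary alcohol, giving net anti-oxygenation at C7/C8 with the acetate already on C10. The weakly basic buffer is chosen so the enal, the acetal and the new acetate survive.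

**Step 8**
Reactants: 13
Product: 14 (C11 allylic alcohol, 10-OAc, 1-O-TIPS)
Conditions: NaBH4 (0.35 equiv), CeCl3·7H2O, MeOH/CH2Cl2, −78 °C
Reagents that add atoms: none (hydride only)
Why: Luche 1,2-reduction of the enal leaves the acetate, acetal and free 7,8-diol intact; this is why the aldehyde oxidation level was used. No stereocentre is created.

**Step 9**
Reactants: 14; 15 (isovaleryl chloride)
Product: 16 (C11 isovalerate)
Conditions: i-PrCH2COCl (1.05 equiv), pyridine, CH2Cl2, −40 → 0 °C
Reagents that add atoms: isovaleryl chloride, CC(C)CC(=O)Cl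
Why: Acylation of the only unhindered primary OH. The C7 secondary OH and C8 tertiary OH are neopentylic and react far more slowly at this stoichiometry and temperature.

**Step 10**
Reactants: 16; 15 (isovaleryl chloride)
Product: 17 (target)
Conditions: TBAF (1.2 equiv), THF, 0 °C, 10 min; then i-PrCH2COCl (3 equiv), pyridine, 0 °C
Reagents that add atoms: isovaleryl chloride, CC(C)CC(=O)Cl
Why: Fluoride removes the anomeric TIPS group and generates the C1 alkoxide, which is acylated in situ, so the C7-OH and C8-OH are not acylated. C1 is set here under anomeric-effect control (pseudo-axial acyloxy, the natural anomer); the minor epimer is removed by chromatography.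

## Compound list
1 | (−)-genipin, methyl (1R,4aS,7aS)-1-hydroxy-7-(hydroxymethyl)-1,4a,5,7a-tetrahydrocyclopenta[c]pyran-4-carboxylate | COC(=O)C1=CO[C@H]([C@H]2[C@@H]1CC=C2CO)O | starting material
2 | tert-butyldimethylsilyl chloride | CC(C)(C)[Si](C)(C)Cl | starting material (reagent)
3 | 10-O-TBS genipin (C1 epimeric lactol) | COC(=O)C1=COC(O)[C@H]2[C@@H]1CC=C2CO[Si](C)(C)C(C)(C)C | intermediate
4 | triisopropylsilyl triflate | CC(C)[Si](C(C)C)(C(C)C)OS(=O)(=O)C(F)(F)F | starting material (reagent)
5 | 1-O-TIPS, 10-O-TBS methyl ester (C1 epimeric mixture) | COC(=O)C1=COC(O[Si](C(C)C)(C(C)C)C(C)C)[C@H]2[C@@H]1CC=C2CO[Si](C)(C)C(C)(C)C | intermediate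
6 | C11 allylic alcohol | OCC1=COC(O[Si](C(C)C)(C(C)C)C(C)C)[C@H]2[C@@H]1CC=C2CO[Si](C)(C)C(C)(C)C | intermediate
7 | C4-formyl enol ether, bis-silyl | O=CC1=COC(O[Si](C(C)C)(C(C)C)C(C)C)[C@H]2[C@@H]1CC=C2CO[Si](C)(C)C(C)(C)C | intermediate
8 | C4-formyl enol ether, 10-OH, 1-O-TIPS | O=CC1=COC(O[Si](C(C)C)(C(C)C)C(C)C)[C@H]2[C@@H]1CC=C2CO | intermediate
9 | tert-butyl hydroperoxide | CC(C)(C)OO | starting material (reagent)
10 | 7β,8β-epoxy alcohol | O=CC1=COC(O[Si](C(C)C)(C(C)C)C(C)C)[C@H]2[C@@H]1C[C@@H]3O[C@]23CO | intermediate
11 | cesium acetate | CC(=O)[O-].[Cs+] | starting material (reagent)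
12 | acetic acid | CC(=O)O | starting material (reagent)
13 | 7β-OH, 8α-OH, 10-OAc enal, 1-O-TIPS | CC(=O)OC[C@]1(O)[C@H]2C(O[Si](C(C)C)(C(C)C)C(C)C)OC=C(C=O)[C@H]2C[C@@H]1O | intermediate
14 | C11 alcohol, 10-OAc, 1-O-TIPS | CC(=O)OC[C@]1(O)[C@H]2C(O[Si](C(C)C)(C(C)C)C(C)C)OC=C(CO)[C@H]2C[C@@H]1O | intermediate
15 | isovaleryl chloride | CC(C)CC(=O)Cl | starting material (reagent)
16 | C11 isovalerate, 10-OAc, 1-O-TIPS | CC(=O)OC[C@]1(O)[C@H]2C(O[Si](C(C)C)(C(C)C)C(C)C)OC=C(COC(=O)CC(C)C)[C@H]2C[C@@H]1O | intermediate
17 | target | CC(=O)OC[C@]1(O)[C@H]2[C@H](OC(=O)CC(C)C)OC=C(COC(=O)CC(C)C)[C@H]2C[C@@H]1O | target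

## Totals
Total steps: 10. Longest linear sequence: 10 (all steps are linear from genipin).

## Three steps most likely to fail
1. **Step 7 (proposed new Payne–acetolysis).**
   - Risks: the Payne equilibrium may not favour the spiro oxirane, attack from the concave α face may be slow, and acetate may open at C8 or migrate.
   - Fallback (known chemistry, different approach): convert the 10-OH of 10 to the tert-butyl carbonate (Boc2O, DMAP). Lewis-acid promotion (Sc(OTf)3) then gives carbonate-directed 5-exo opening at C8 with inversion, forming an 8,10-cyclic carbonate and the free 7β-OH. Methanolysis releases the 7,8,10-triol, and selective primary acetylation (Ac2O, pyridine, −20 °C) gives 13.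
2. **Step 10 (anomeric acylation).**
   - Risks: the wrong C1 anomer, or acylation of C7-OH.
   - Fallback: protect C7-OH as its TES ether, remove TIPS with TBAF/AcOH, acylate the lactol by Steglich coupling (isovaleric acid, EDC, DMAP), equilibrate to the natural anomer with DBU, then remove TES with HF·pyridine.
3. **Step 6 (epoxidation face selectivity and chemoselectivity with the enal present).**
   - Risks: wrong-face epoxide, or TBHP interacting with the aldehyde.
   - Fallback: use reagent-controlled Sharpless asymmetric epoxidation (Ti(OiPr)4, the matched DET enantiomer, TBHP, −20 °C) to override the substrate's facial bias.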